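**Retrosynthetic overview**

1. Target 27 ← diangelate 24 (the vinyl group on C11 is a masked C12 hydroxymethyl) ← diol 21 (C8–OH from a C8–Si bond, C10–OH from an acetate).
2. 21 ← tricyclic enone 18: the C3 methyl comes from a cuprate addition, and the six-membered ring is closed last by aldol condensation (C3–C4).
3. Key disconnection: enone 18 ← bicyclo[4.1.1]octane 16 ← acyclic enal–allylsilane 15. A cationic stepwise [2+2] makes the two C–C bonds that the biosynthesis forms from the humulyl cation, in the same order and polarity: C1–C6 first (himachalyl-type cation at C7), then C2–C7 (longipinyl-type closure).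
4. 15 ← iridium-catalysed tert-(hydroxy)prenylation (sets C10 and C11) and a Wittig reaction; the allylsilane stereocentre C8 comes from a copper-catalysed conjugate silylation of dienynoate 6.
5. Ring order: seven-membered ring and cyclobutane together in one flask, then the six-membered ring.

Assumption 1: locants C1–C15 in the names are biogenetic (farnesyl) locants: six-membered ring C1–C6 (C5 is the ketone carbon); cyclobutane C1, C2, C7, C6; bridge C8–C11 joining C7 to C1; C12 = CH2OH carbon and C13 = methyl on C11; C14 = methyl on C7; C15 = methyl on C3.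

Assumption 2: the chiral ligand in step 4 is taken to induce the sense written; if it induces the opposite sense, its enantiomer is used. In step 6 the ligand enantiomer is chosen to deliver 11.

**Route**

Step 1
Reactants: 1 ethynyl(trimethyl)silane
Product: 2 3-(trimethylsilyl)prop-2-ynal
Conditions: n-BuLi, THF, −78 °C; DMF, −78 to 0 °C; inverse quench into cold 1 M HCl
Reagents that add atoms: N,N-dimethylformamide, CN(C)C=O
Why: Formylation of the lithium acetylide with DMF is a standard route to silyl ynals; no stereocentre is formed.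

Step 2
Reactants: 2 3-(trimethylsilyl)prop-2-ynal; 3 2-(triphenyl-λ5-phosphanylidene)propanal
Product: 4 (2E)-2-methyl-5-(trimethylsilyl)pent-2-en-4-ynal
Conditions: CH2Cl2, 25 °C
Reagents that add atoms: 2-(triphenyl-λ5-phosphanylidene)propanal (3), CC(C=O)=P(c1ccccc1)(c1ccccc1)c1ccccc1
Why: Wittig olefination with the stabilised α-methyl formyl ylide gives the (E)-trisubstituted C6=C7 bond, with the formyl group trans to the alkynyl group as usual for stabilised ylides.

Step 3
Reactants: 4 (2E)-2-methyl-5-(trimethylsilyl)pent-2-en-4-ynal; 5 triethyl phosphonoacetate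
Product: 6 ethyl (2E,4E)-4-methyl-7-(trimethylsilyl)hepta-2,4-dien-6-ynoate
Conditions: NaH, THF, 0 to 25 °C
Reagents that add atoms: triethyl phosphonoacetate (5), CCOC(=O)CP(=O)(OCC)OCC
Why: Horner–Wadsworth–Emmons olefination gives the (E)-enoate (C8=C9) and completes the conjugate acceptor.

Step 4
Reactants: 6 ethyl (2E,4E)-4-methyl-7-(trimethylsilyl)hepta-2,4-dien-6-ynoate; 7 2-[dimethyl(phenyl)silyl]-4,4,5,5-tetramethyl-1,3,2-dioxaborolane
Product: 8 ethyl (3R,4E)-3-[dimethyl(phenyl)silyl]-4-methyl-7-(trimethylsilyl)hept-4-en-6-ynoate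
Conditions: CuCl (5 mol %), chiral imidazolinium salt (NHC precursor, 5.5 mol %), NaOt-Bu (11 mol %), THF, −78 °C; aqueous work-up
Reagents that add atoms: 2-[dimethyl(phenyl)silyl]-4,4,5,5-tetramethyl-1,3,2-dioxaborolane (7), C[Si](C)(c1ccccc1)B1OC(C)(C)C(C)(C)O1
Why: NHC–copper-catalysed enantioselective conjugate silyl addition with a silylboronate; the chiral copper–silyl complex is expected to add 1,4 at the unhindered β-carbon C8 and sets it (R) by catalyst control, leaving the (E)-C6=C7 bond as a stereodefined allylsilane.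

Step 5
Reactants: 8 ethyl (3R,4E)-3-[dimethyl(phenyl)silyl]-4-methyl-7-(trimethylsilyl)hept-4-en-6-ynoate
Product: 9 (3R,4E)-3-[dimethyl(phenyl)silyl]-4-methyl-7-(trimethylsilyl)hept-4-en-6-yn-1-ol
Conditions: i-Bu2AlH (2.5 equiv), CH2Cl2, −78 to 0 °C
Reagents that add atoms: none
Why: Aluminium hydride reduction of the ester to the primary alcohol (C10) leaves the C8 stereocentre, the allylsilane and the silyl alkyne untouched.

Step 6
Reactants: 9 (3R,4E)-3-[dimethyl(phenyl)silyl]-4-methyl-7-(trimethylsilyl)hept-4-en-6-yn-1-ol; 10 2-methyl-2-vinyloxirane (isoprene monoxide, racemic)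
Product: 11 (2R,3R,5R,6E)-5-[dimethyl(phenyl)silyl]-2-ethenyl-2,6-dimethyl-9-(trimethylsilyl)non-6-en-8-yne-1,3-diol
Conditions: Ir(allyl)(Tol-BINAP)(4-cyano-3-nitrobenzoate) (5 mol %; ligand enantiomer chosen for the (2R,3R,5R)-diol), K3PO4 (5 mol %), THF, 60 °C
Reagents that add atoms: 2-methyl-2-vinyloxirane (10), CC1(C=C)CO1
Why: Iridium-catalysed redox-neutral tert-(hydroxy)prenylation of a primary alcohol (transfer-hydrogenative carbonyl allylation through a chair-like transition state) forms the C10–C11 bond and sets C10 (R) and the quaternary C11 (R) with anti selectivity (carbinol OH anti to CH2OH) under catalyst control.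

Step 7
Reactants: 11 (2R,3R,5R,6E)-5-[dimethyl(phenyl)silyl]-2-ethenyl-2,6-dimethyl-9-(trimethylsilyl)non-6-en-8-yne-1,3-diol; 12 2-(triphenyl-λ5-phosphanylidene)acetaldehyde
Product: 14 (2E,4R,5R,7R,8E)-7-[dimethyl(phenyl)silyl]-4-ethenyl-5-hydroxy-4,8-dimethyl-11-(trimethylsilyl)undeca-2,8-dien-10-ynal, via hydroxy aldehyde 13 (not isolated)
Conditions: TEMPO (10 mol %), PhI(OAc)2 (1.1 equiv), CH2Cl2, 25 °C; then 12, PhMe, 80 °C
Reagents that add atoms: 2-(triphenyl-λ5-phosphanylidene)acetaldehyde (12), O=CC=P(c1ccccc1)(c1ccccc1)c1ccccc1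
Why: TEMPO/PhI(OAc)2 oxidises only the primary alcohol and Wittig olefination of the non-enolisable aldehyde gives the (E)-enal; the former CH2OH carbon becomes C1 and the vinyl group is kept as a masked C12, which turns the anti adduct into the C10/C11 relationship of the target.

Step 8
Reactants: 14 (2E,4R,5R,7R,8E)-7-[dimethyl(phenyl)silyl]-4-ethenyl-5-hydroxy-4,8-dimethyl-11-(trimethylsilyl)undeca-2,8-dien-10-ynal
Product: 15 (2E,4R,5R,7R,8E)-5-acetoxy-7-[dimethyl(phenyl)silyl]-4-ethenyl-4,8-dimethyl-11-(trimethylsilyl)undeca-2,8-dien-10-ynal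
Conditions: Ac2O, pyridine, DMAP (cat.), CH2Cl2, 25 °C
Reagents that add atoms: acetic anhydride, CC(=O)OC(C)=O
Why: Acetylation turns O10 into a non-nucleophilic ester so that it cannot trap the C7 cation of step 9 as a tetrahydrofuran; no stereocentre changes.

Step 9
Reactants: 15 (2E,4R,5R,7R,8E)-5-acetoxy-7-[dimethyl(phenyl)silyl]-4-ethenyl-4,8-dimethyl-11-(trimethylsilyl)undeca-2,8-dien-10-ynal
Product: 16 bicyclo[4.1.1]octane aldehyde: cyclobutane C1/C2/C7/C6 bridged by C8–C11; CHO on C2 and C≡C–SiMe3 on C6, both anti to the C8–C11 bridge; CH3 on C7; SiMe2Ph on C8 (anti to the C7–C2 bond); OAc on C10; CH3 and vinyl on C11; all centres arranged as in 27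
Conditions: Me3SiNTf2 (10 mol %), CH2Cl2 (0.005 M), −78 to −40 °C; pyridine quench at −78 °C
Reagents that add atoms: none
Why: Proposed new method: the silyl Lewis acid turns the enal into a 1-silyloxyallyl cation whose terminus C1 is attacked by C6 of the allylsilane anti to silicon (SE2′), which closes the seven-membered ring and gives a β-silyl-stabilised tertiary cation at C7 (the counterpart of the himachalyl cation) that is captured by C2 of the silyl enol ether, again anti to silicon, before desilylation (non-nucleophilic NTf2 counter-ion, low temperature), so that C8 fixes C1, C2, C6 and C7, the E,E geometry and the tether place CHO and alkynyl exo, and silicon stays on C8; the closest known reactions are the triflimide- or TiCl4-promoted stepwise [2+2] cycloadditions of allylsilanes with α,β-unsaturated carbonyl compounds and the Gassman cationic [2+2] of alkoxyallyl cations with alkenes.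

Step 10
Reactants: 16 bicyclo[4.1.1]octane aldehyde
Product: 18 tricyclic enone: 15-norlongipin-3-en-5-one core with 10-OAc, 8-SiMe2Ph and vinyl in place of CH2OH on C11, via keto aldehyde 17 (not isolated)
Conditions: Ph3PAuNTf2 (5 mol %), H2O (5 equiv), 1,4-dioxane, 60 °C; then pyrrolidine (0.5 equiv), AcOH (0.5 equiv), 60 °C
Reagents that add atoms: water, O
Why: Gold-catalysed Markovnikov hydration (with loss of the alkynyl silyl group) unveils the methyl ketone on C6, and its amine-catalysed intramolecular aldol condensation with the cis-disposed aldehyde on C2 closes the six-membered ring (C3–C4) as the enone; no new stereocentre is formed.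

Step 11
Reactants: 18 tricyclic enone
Product: 19 ketone: 10-acetoxy-8-[dimethyl(phenyl)silyl]-11-vinyl-longipinan-5-one skeleton with (3R)-methyl
Conditions: Me2CuLi (3 equiv), Et2O, −78 to −40 °C; aqueous NH4Cl
Reagents that add atoms: lithium dimethylcuprate, [Li+].C[Cu-]C
Why: Conjugate addition of the Gilman cuprate delivers the methyl group to C3 from the face of the C1–H bridge, anti to the C7 methyl that shields the other face (as in additions to apoverbenone-type enones), giving the 3R centre.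

Step 12
Reactants: 19 ketone
Product: 21 diol: 8,10-dihydroxy-11-vinyl-longipinan-5-one skeleton, via fluorosilane 20 (not isolated)
Conditions: HBF4·OEt2, CH2Cl2, 0 °C; then H2O2 (30 %), KF, K2CO3, THF/MeOH, 40 °C
Reagents that add atoms: hydrogen peroxide, OO; tetrafluoroboric acid (fluorine in 20 only), F[B-](F)(F)F.[H+]
Why: Fleming–Tamao oxidation (protodesilylation of the phenyl group, then peroxide-induced 1,2-shift from silicon to oxygen) converts C8–Si into C8–OH with retention, and the carbonate/methanol medium removes the acetate in the same flask.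

Step 13
Reactants: 21 diol; 22 (Z)-2-methylbut-2-enoic acid (angelic acid)
Product: 24 diangelate: 8,10-bis(angeloyloxy)-11-vinyl-longipinan-5-one skeleton, via mixed anhydride 23 (not isolated)
Conditions: 22 (5 equiv), 2,4,6-Cl3C6H2COCl (5 equiv), Et3N, PhMe, 25 °C; then 21, 80 °C
Reagents that add atoms: (Z)-2-methylbut-2-enoic acid (22), C/C=C(/C)C(=O)O; 2,4,6-trichlorobenzoyl chloride (atoms in 23 only), O=C(Cl)c1c(Cl)cc(Cl)cc1Cl
Why: Yamaguchi-type esterification through the mixed trichlorobenzoic anhydride, run without a nucleophilic catalyst, acylates both hindered secondary alcohols while keeping the (Z) geometry of the angeloyl groups.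

Step 14
Reactants: 24 diangelate
Product: 27 (1S,2S,3R,6R,7R,8R,10R,11S)-8,10-bis(angeloyloxy)-12-hydroxylongipinan-5-one (CNP0287707.1), via vicinal diol 25 (not isolated), via aldehyde 26 (not isolated)
Conditions: OsO4 (2 mol %), NaIO4 (4 equiv), 2,6-lutidine, dioxane/H2O, 25 °C; extractive work-up; NaBH4 (1 equiv), MeOH/CH2Cl2, −78 °C
Reagents that add atoms: osmium tetroxide, O=[Os](=O)(=O)=O; sodium periodate (terminal oxidant), [Na+].[O-]I(=O)(=O)=O
Why: Lemieux–Johnson cleavage is expected to occur at the monosubstituted vinyl group because the electron-poor (Z)-trisubstituted angelate double bonds are poor osmylation substrates, and low-temperature borohydride reduction of the aldehyde (faster than the hindered ketone) gives the C12 alcohol with C11 unchanged.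

**Compound list**

1 | ethynyl(trimethyl)silane | C#C[Si](C)(C)C | starting material
2 | 3-(trimethylsilyl)prop-2-ynal | O=CC#C[Si](C)(C)C | intermediate
3 | 2-(triphenyl-λ5-phosphanylidene)propanal | CC(C=O)=P(c1ccccc1)(c1ccccc1)c1ccccc1 | starting material
4 | (2E)-2-methyl-5-(trimethylsilyl)pent-2-en-4-ynal | O=C/C(C)=C/C#C[Si](C)(C)C | intermediate
5 | triethyl phosphonoacetate | CCOC(=O)CP(=O)(OCC)OCC | starting material
6 | ethyl (2E,4E)-4-methyl-7-(trimethylsilyl)hepta-2,4-dien-6-ynoate | CCOC(=O)/C=C/C(C)=C/C#C[Si](C)(C)C | intermediate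
7 | 2-[dimethyl(phenyl)silyl]-4,4,5,5-tetramethyl-1,3,2-dioxaborolane | C[Si](C)(c1ccccc1)B1OC(C)(C)C(C)(C)O1 | starting material
8 | ethyl (3R,4E)-3-[dimethyl(phenyl)silyl]-4-methyl-7-(trimethylsilyl)hept-4-en-6-ynoate | CCOC(=O)C[C@@H]([Si](C)(C)c1ccccc1)/C(C)=C/C#C[Si](C)(C)C | intermediate
9 | (3R,4E)-3-[dimethyl(phenyl)silyl]-4-methyl-7-(trimethylsilyl)hept-4-en-6-yn-1-ol | OCC[C@@H]([Si](C)(C)c1ccccc1)/C(C)=C/C#C[Si](C)(C)C | intermediate
10 | 2-methyl-2-vinyloxirane (racemic) | CC1(C=C)CO1 | starting material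
11 | (2R,3R,5R,6E)-5-[dimethyl(phenyl)silyl]-2-ethenyl-2,6-dimethyl-9-(trimethylsilyl)non-6-en-8-yne-1,3-diol | O[C@@H]([C@](C)(C=C)CO)C[C@@H]([Si](C)(C)c1ccccc1)/C(C)=C/C#C[Si](C)(C)C | intermediate
12 | 2-(triphenyl-λ5-phosphanylidene)acetaldehyde | O=CC=P(c1ccccc1)(c1ccccc1)c1ccccc1 | starting material
13 | (2S,3R,5R,6E)-5-[dimethyl(phenyl)silyl]-2-ethenyl-3-hydroxy-2,6-dimethyl-9-(trimethylsilyl)non-6-en-8-ynal | O[C@@H]([C@](C)(C=C)C=O)C[C@@H]([Si](C)(C)c1ccccc1)/C(C)=C/C#C[Si](C)(C)C | intermediate (not isolated)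
14 | (2E,4R,5R,7R,8E)-7-[dimethyl(phenyl)silyl]-4-ethenyl-5-hydroxy-4,8-dimethyl-11-(trimethylsilyl)undeca-2,8-dien-10-ynal | O[C@@H]([C@](C)(C=C)/C=C/C=O)C[C@@H]([Si](C)(C)c1ccccc1)/C(C)=C/C#C[Si](C)(C)C | intermediate
15 | (2E,4R,5R,7R,8E)-5-acetoxy-7-[dimethyl(phenyl)silyl]-4-ethenyl-4,8-dimethyl-11-(trimethylsilyl)undeca-2,8-dien-10-ynal | CC(=O)O[C@@H]([C@](C)(C=C)/C=C/C=O)C[C@@H]([Si](C)(C)c1ccccc1)/C(C)=C/C#C[Si](C)(C)C | intermediate
16 | bicyclo[4.1.1]octane aldehyde (2-exo-CHO, 6-exo-C≡C–SiMe3, 8-SiMe2Ph, 10-OAc, 11-vinyl) | CC(=O)O[C@@H]1C[C@@H]([Si](C)(C)c2ccccc2)[C@]3(C)[C@@H](C=O)[C@@H]([C@H]3C#C[Si](C)(C)C)[C@@]1(C)C=C | intermediate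
17 | keto aldehyde (16 with acetyl on C6) | CC(=O)O[C@@H]1C[C@@H]([Si](C)(C)c2ccccc2)[C@]3(C)[C@@H](C=O)[C@@H]([C@H]3C(C)=O)[C@@]1(C)C=C | intermediate (not isolated)
18 | tricyclic enone (15-norlongipin-3-en-5-one core, 10-OAc, 8-SiMe2Ph, 11-vinyl) | CC(=O)O[C@@H]1C[C@@H]([Si](C)(C)c2ccccc2)[C@]3(C)[C@@H]4[C@@H]([C@H]3C(=O)C=C4)[C@@]1(C)C=C | intermediate
19 | (3R)-methyl ketone (10-OAc, 8-SiMe2Ph, 11-vinyl longipinan-5-one skeleton) | CC(=O)O[C@@H]1C[C@@H]([Si](C)(C)c2ccccc2)[C@]3(C)[C@@H]4[C@@H]([C@H]3C(=O)C[C@H]4C)[C@@]1(C)C=C | intermediate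
20 | fluorosilane (19 with SiMe2F on C8) | CC(=O)O[C@@H]1C[C@@H]([Si](C)(C)F)[C@]3(C)[C@@H]4[C@@H]([C@H]3C(=O)C[C@H]4C)[C@@]1(C)C=C | intermediate (not isolated)
21 | 8,10-diol (11-vinyl longipinan-5-one skeleton) | O[C@@H]1C[C@@H](O)[C@]3(C)[C@@H]4[C@@H]([C@H]3C(=O)C[C@H]4C)[C@@]1(C)C=C | intermediate
22 | (Z)-2-methylbut-2-enoic acid (angelic acid) | C/C=C(/C)C(=O)O | starting material
23 | (Z)-2-methylbut-2-enoic 2,4,6-trichlorobenzoic anhydride | C/C=C(/C)C(=O)OC(=O)c1c(Cl)cc(Cl)cc1Cl | intermediate (not isolated)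
24 | 8,10-diangelate (11-vinyl) | C/C=C(/C)C(=O)O[C@@H]1C[C@@H](OC(=O)/C(C)=C\C)[C@]2(C)[C@@H]3[C@@H]([C@H]2C(=O)C[C@H]3C)[C@@]1(C)C=C | intermediate
25 | vicinal diol from the vinyl group of 24 (new carbinol centre unassigned) | C/C=C(/C)C(=O)O[C@@H]1C[C@@H](OC(=O)/C(C)=C\C)[C@]2(C)[C@@H]3[C@@H]([C@H]2C(=O)C[C@H]3C)[C@@]1(C)C(O)CO | intermediate (not isolated)
26 | C12 aldehyde | C/C=C(/C)C(=O)O[C@@H]1C[C@@H](OC(=O)/C(C)=C\C)[C@]2(C)[C@@H]3[C@@H]([C@H]2C(=O)C[C@H]3C)[C@@]1(C)C=O | intermediate (not isolated)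
27 | (1S,2S,3R,6R,7R,8R,10R,11S)-8,10-bis(angeloyloxy)-12-hydroxylongipinan-5-one (CNP0287707.1) | C/C=C(/C)C(=O)O[C@@H]1C[C@@H](OC(=O)/C(C)=C\C)[C@]2(C)[C@@H]3[C@@H]([C@H]2C(=O)C[C@H]3C)[C@@]1(C)CO | target

**Totals**

Total step count: 14. Longest linear sequence: 14 steps (1 → 27); all other building blocks are purchased.

**Three steps most likely to fail, with fallbacks**

Step 9 (the one-flask ring formation) may stop at the desilylated open product or drift to a cyclopentane by silyl shift. The fallback sets out from 15 and comes back at 21. It accepts desilylation and builds the cyclobutane in a separate cationic step. 15 is treated with TiCl4 (CH2Cl2, −78 °C) to give on purpose the Hosomi–Sakurai product, cycloheptene aldehyde F3 (C1–C6 bond formed anti to silicon, C7=C8 olefin). Gold-catalysed hydration and aldol condensation as in step 10 give the cis-fused bicyclic enone F4. m-CPBA epoxidises the trisubstituted C7=C8 bond from the convex face to give epoxide F5. LiN(SiMe3)2/TBSCl at −78 °C gives the silyl dienol ether F6. BF3·OEt2 at −78 °C then opens the epoxide at the tertiary C7 with C2 (4-exo, anti) to give the 8-hydroxy tricyclic enone F7, with O8 placed as in the target. Me2CuLi gives the hydroxy acetate F8, and K2CO3/MeOH returns to 21.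

Step 4 may give 1,6- or 1,8-silyl addition on the extended acceptor. The fallback sets out from 2 and comes back at 8. It makes the C7–C8 bond instead of the C8–Si bond. Boron-Wittig olefination of 2 with 1,1-bis(pinacolboryl)ethane and LiTMP gives (Z)-4,4,5,5-tetramethyl-2-[5-(trimethylsilyl)pent-2-en-4-yn-2-yl]-1,3,2-dioxaborolane F1 (boron trans to the alkynyl group). Its rhodium-catalysed asymmetric 1,4-addition (Rh(acac)(C2H4)2, the BINAP enantiomer that furnishes the (R)-allylsilane, aqueous KOH, dioxane, 50 °C) to ethyl (2E)-3-[dimethyl(phenyl)silyl]prop-2-enoate F2 (from ethyl propiolate and PhMe2SiH with Pt2(dvds)3) gives 8 with unambiguous regiochemistry.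

Step 14 may also oxidise the angelate double bonds. The fallback sets out from 21 and comes back at 27. It cleaves the vinyl group before any angelate is present. Ozonolysis of 21 (O3, CH2Cl2/MeOH, −78 °C, then NaBH4 at −78 °C) gives the 8,10,12-triol F9. TBSCl/imidazole silylates only the primary hydroxyl to give the 12-silyl ether F10. Double angeloylation as in step 13 gives the diangelate silyl ether F11, and HF·pyridine gives 27.

Further compounds
F1 | step 4 | (Z)-4,4,5,5-tetramethyl-2-[5-(trimethylsilyl)pent-2-en-4-yn-2-yl]-1,3,2-dioxaborolane | C/C(B1OC(C)(C)C(C)(C)O1)=C\C#C[Si](C)(C)C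
F2 | step 4 | ethyl (2E)-3-[dimethyl(phenyl)silyl]prop-2-enoate | CCOC(=O)/C=C/[Si](C)(C)c1ccccc1
F3 | step 9 | cycloheptene aldehyde (C7=C8, CH2CHO on C1, C≡C–SiMe3 on C6, 10-OAc, 11-vinyl) | CC(=O)O[C@@H]1CC=C(C)[C@H](C#C[Si](C)(C)C)[C@H](CC=O)[C@@]1(C)C=C
F4 | step 9 | cis-fused bicyclic enone (C3=C4–C5=O, C7=C8) | CC(=O)O[C@@H]1CC=C(C)[C@@H]2C(=O)C=CC[C@@H]2[C@@]1(C)C=C
F5 | step 9 | 7,8-epoxide of F4 | CC(=O)O[C@@H]1C[C@H]3O[C@@]3(C)[C@@H]2C(=O)C=CC[C@@H]2[C@@]1(C)C=C
F6 | step 9 | tert-butyldimethylsilyl dienol ether of F5 | CC(=O)O[C@@H]1C[C@H]3O[C@@]3(C)[C@@H]2C(O[Si](C)(C)C(C)(C)C)=CC=C[C@@H]2[C@@]1(C)C=C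
F7 | step 9 | 8-hydroxy tricyclic enone (10-OAc, 11-vinyl) | CC(=O)O[C@@H]1C[C@@H](O)[C@]3(C)[C@@H]4[C@@H]([C@H]3C(=O)C=C4)[C@@]1(C)C=C
F8 | step 9 | 8-hydroxy-10-acetoxy (3R)-methyl ketone | CC(=O)O[C@@H]1C[C@@H](O)[C@]3(C)[C@@H]4[C@@H]([C@H]3C(=O)C[C@H]4C)[C@@]1(C)C=C
F9 | step 14 | 8,10,12-trihydroxylongipinan-5-one | O[C@@H]1C[C@@H](O)[C@]3(C)[C@@H]4[C@@H]([C@H]3C(=O)C[C@H]4C)[C@@]1(C)CO
F10 | step 14 | 12-O-tert-butyldimethylsilyl ether of F9 | O[C@@H]1C[C@@H](O)[C@]3(C)[C@@H]4[C@@H]([C@H]3C(=O)C[C@H]4C)[C@@]1(C)CO[Si](C)(C)C(C)(C)C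
F11 | step 14 | 8,10-diangelate of F10 | C/C=C(/C)C(=O)O[C@@H]1C[C@@H](OC(=O)/C(C)=C\C)[C@]2(C)[C@@H]3[C@@H]([C@H]2C(=O)C[C@H]3C)[C@@]1(C)CO[Si](C)(C)C(C)(C)C
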